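The drimane core is cut at C1–C10 and C4–C5, the two bonds that flank the ring fusion on the ring A side. This reduces ring A to ethyl vinyl ketone and leaves ring B as a 2-methylcyclohexanone. A single base-mediated Michael–aldol–dehydration sequence makes both bonds, closes ring A with its C3 carbonyl and one C4 methyl, and fixes quaternary C10. The precursor is (5S)-dihydrocarvone. Its isopropenyl group, on the future C7, directs the facial course at C10 and is afterwards degraded to a C7 oxygen. From that oxygen the C7=C8 alkene and the axial C9–C11 bond are developed by a Wittig–Still rearrangement before Mitsunobu coupling with isofraxidin.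

Key step: step 2

Remark: drimane numbering is used for all bicyclic compounds (C11 on C9, C12 on C8, methyl groups on C4 and C10), and β is the face of the C10 methyl group. The target SMILES is read as 5α-H, 10β-CH3, 9β-H with C11 α (axial), that is (1R,4aR,8aS) in naphthalene numbering. The 4aS centre made in step 2 is this same C10.

Step 1
Reactants: 1 (S)-carvone
Product: 3 (5S)-dihydrocarvone (C2 epimer mixture), via lithium enolate 2 (not isolated)
Conditions: LiBH(s-Bu)3, THF, −78 °C; then H2O
Reagents that add atoms: none
Why: Conjugate (1,4-) hydride reduction: the bulky trialkylborohydride delivers hydride to the unhindered β-CH of the cyclohexenone and leaves the isolated isopropenyl alkene and the C5 stereocentre alone, while the C2 epimer mixture formed on protonation of enolate 2 is harmless because C2 is planarised again in step 2.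

Step 2
Reactants: 3 (5S)-dihydrocarvone; 4 ethyl vinyl ketone
Product: 7 (4aS,7S)-1,4a-dimethyl-7-(prop-1-en-2-yl)-4,4a,5,6,7,8-hexahydronaphthalen-2(3H)-one, via Michael adduct dione 5 (not isolated), via aldol ketol 6 (not isolated)
Conditions: KOH (0.3 equiv), EtOH, −10 to 0 °C, slow addition of 4; then reflux
Reagents that add atoms: ethyl vinyl ketone (4), CCC(=O)C=C
Why: KOH equilibrates the enolates of 3, and the more substituted one (planar at the methyl-bearing carbon, so both C2 epimers converge) adds to the terminal carbon of 4 to form C1–C10 and dione 5; the ethyl ketone of 5 then enolises towards its CH2 group (C4), which attacks the ring carbonyl (C5) to give ketol 6, and E1cB loss of water on heating leaves the C4=C5 enone 7. The closest known reaction type is the Robinson annulation of 2-alkylcyclohexanones with alkyl vinyl ketones. Ring A closes in a 6-(enolendo)-exo-trig aldol addition. C10 is the only lasting new stereocentre and is controlled by the C7 isopropenyl group: with that group equatorial on the half-chair enolate, stereoelectronically favoured axial attack through a chair-like transition state brings 4 in on the face cis to it, so the methyl group ends up trans to the isopropenyl group (10β-CH3, 7α-isopropenyl, 4aS). The step needs regioselectivity for the tetrasubstituted enolate, which the reversible protic base medium secures, and facial selectivity, which rests on the 1,4-relationship just described; the C10 epimer would be removed by chromatography of 7. Slow addition of 4 in the cold holds back its polymerisation and a second Michael addition.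

Step 3
Reactants: 7 (4aS,7S)-enone
Product: 9 (4aS,7S,8aR)-1,1,4a-trimethyl-7-(prop-1-en-2-yl)octahydronaphthalen-2(1H)-one (trans-decalone; 5α-H; 10β-CH3; 7α-isopropenyl), via lithium C3–C4 enolate 8 (not isolated)
Conditions: Li (2.5 equiv), t-BuOH (1 equiv), NH3(l)/THF, −78 to −33 °C; then MeI, −33 °C to rt
Reagents that add atoms: iodomethane, CI
Why: Stork reductive alkylation (dissolving-metal enone reduction followed by enolate trapping): the β-carbon C5 is protonated axially on the α face to give the trans-decalin (5α-H anti to the 10β-methyl), the regiodefined enolate 8 is then methylated at C4 to complete the non-stereogenic gem-dimethyl group, and the unconjugated isopropenyl alkene is inert to Li/NH3.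

Step 4
Reactants: 9 trans-decalone
Product: 10 3,3-ethylenedioxy ketal of 9
Conditions: HOCH2CH2OH, p-TsOH·H2O (cat.), benzene, reflux, Dean–Stark
Reagents that add atoms: ethylene glycol, OCCO
Why: Acid-catalysed ketalisation with azeotropic removal of water, a standard protection of 4,4-dimethyl-3-decalones, masks the only carbonyl so that the later peracid and enolate chemistry is confined to ring B, and the catalytic acid loading keeps the isopropenyl alkene from migrating.

Step 5
Reactants: 10 isopropenyl ketal
Product: 12 7α-acetyl-3,3-ethylenedioxy-4,4,10β-trimethyl-trans-decalin (5α-H), via secondary ozonide 11 (not isolated)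
Conditions: O3, CH2Cl2, −78 °C; then PPh3, −78 °C to rt
Reagents that add atoms: ozone, [O-][O+]=O
Why: Ozonolysis (Criegee mechanism) of the only alkene followed by reductive cleavage of ozonide 11 gives the methyl ketone, the ketone-derived dioxolane offers ozone no acetal C–H to attack, and the C7 configuration is retained although its integrity is immaterial because C7 becomes sp2 in step 8.

Step 6
Reactants: 12 methyl ketone
Product: 13 7α-acetoxy-3,3-ethylenedioxy-4,4,10β-trimethyl-trans-decalin (5α-H)
Conditions: m-CPBA, NaHCO3 (buffer), CH2Cl2, rt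
Reagents that add atoms: m-chloroperoxybenzoic acid, OOC(=O)c1cccc(Cl)c1
Why: Baeyer–Villiger oxidation: in the peracid adduct the secondary C7 migrates in preference to methyl and does so with retention, giving the 7α-acetate, while the buffer shields the ketal from the carboxylic acid formed.

Step 7
Reactants: 13 acetate
Product: 14 3,3-ethylenedioxy-4,4,10β-trimethyl-trans-decalin-7α-ol (5α-H)
Conditions: K2CO3 (0.2 equiv), MeOH, rt
Reagents that add atoms: none
Why: Base-catalysed transesterification (methanolysis) of a secondary acetate, to which the ketal is inert.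

Step 8
Reactants: 14 7α-alcohol
Product: 15 3,3-ethylenedioxy-4,4,10β-trimethyl-trans-decalin-7-one (5α-H)
Conditions: n-Pr4N[RuO4] (5 mol %), N-methylmorpholine N-oxide, 4 Å MS, CH2Cl2, rt
Reagents that add atoms: none
Why: Ley–Griffith oxidation of the secondary alcohol under neutral, anhydrous conditions that spare the ketal, the sacrificial C7 stereocentre being erased here.

Step 9
Reactants: 15 7-ketone
Product: 17 3,3-ethylenedioxy-11-nordriman-7-one (8α-CH3 equatorial; 5α-H), via lithium C7–C8 enolate 16 (not isolated)
Conditions: LiN(i-Pr)2, THF, −78 °C; then MeI, DMPU, −78 to −20 °C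
Reagents that add atoms: iodomethane, CI
Why: Kinetic enolate alkylation: deprotonation occurs at C8 rather than C6, as in trans-fused 3-keto steroids that enolise towards C2 and the more so here because the axial 6β-H is flanked by the axial C4 and C10 methyl groups, and methyl iodide should enter from the α face opposite to the 10β-methyl to give the equatorial 8α-methyl ketone, a centre that is erased in step 10.

Step 10
Reactants: 17 8-methyl ketone
Product: 19 3,3-ethylenedioxy-7-(trimethylsilyloxy)-11-nordrim-7-ene, via bromomagnesium enolate 18 (not isolated)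
Conditions: i-Pr2NMgBr (from MeMgBr and i-Pr2NH), Et2O, rt; then Me3SiCl, Et3N, HMPA, rt
Reagents that add atoms: chlorotrimethylsilane, C[Si](C)(C)Cl
Why: Thermodynamic silyl enol ether formation with a bromomagnesium dialkylamide under equilibrating conditions gives the more substituted C7=C8 enolate 18, a preference reinforced by the trans-decalin bias against C6 enolisation, and the wholly basic medium leaves the ketal untouched.

Step 11
Reactants: 19 silyl enol ether
Product: 20 3,3-ethylenedioxy-11-nordrim-8-en-7-one
Conditions: Pd(OAc)2 (1.05 equiv), MeCN, rt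
Reagents that add atoms: none
Why: Saegusa–Ito oxidation: the divalent palladium enolate bound at C8 undergoes β-hydride elimination with a C9 hydrogen to give the conjugated endocyclic C8=C9 enone, and any exocyclic methylene isomer is expected to be funnelled to it by palladium hydride re-addition.

Step 12
Reactants: 20 enone
Product: 21 3,3-ethylenedioxy-11-nordrim-8-en-7α-ol
Conditions: LiBH(s-Bu)3, THF, −78 °C; then H2O
Reagents that add atoms: none
Why: Diastereoselective 1,2-reduction: conjugate delivery is disfavoured because the β-carbon C9 is neopentyl (next to quaternary C10), and the bulky borohydride attacks the C7 carbonyl along the equatorial trajectory from the β face, as it does with steroidal 1-en-3-ones and 4-en-3-ones, which sets the pseudoaxial 7α-hydroxyl group.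

Step 13
Reactants: 21 7α-allylic alcohol; 22 tributyl(iodomethyl)stannane
Product: 24 3,3-ethylenedioxy-7α-(tributylstannylmethoxy)-11-nordrim-8-ene, via potassium alkoxide 23 (not isolated)
Conditions: KH, THF, 0 °C to rt; then 22, 18-crown-6 (cat.), rt
Reagents that add atoms: tributyl(iodomethyl)stannane (22), CCCC[Sn](CCCC)(CCCC)CI
Why: Williamson etherification: alkoxide 23 displaces iodide from the unhindered iodomethyl carbon in an SN2 reaction, so the C7–O bond and its configuration are untouched.

Step 14
Reactants: 24 stannylmethyl ether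
Product: 26 3,3-ethylenedioxy-9-epi-drim-7-en-11-ol (9β-H; C11 α and axial), via lithiomethyl ether 25 (not isolated)
Conditions: n-BuLi, THF, −78 °C; then H2O
Reagents that add atoms: none
Why: Wittig–Still rearrangement: tin–lithium exchange gives the unstabilised α-alkoxy carbanion 25, which undergoes a concerted suprafacial [2,3]-sigmatropic shift through a five-membered envelope transition state, so that the pseudoaxial 7α-oxygen hands its CH2 group to the α face of C9 (anti to the 10β-methyl), setting the axial C9–C11 bond and moving the alkene to C7=C8.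

Step 15
Reactants: 26 homoallylic alcohol; 27 isofraxidin
Product: 28 isofraxidin 3,3-ethylenedioxy-9-epi-drim-7-en-11-yl ether
Conditions: PPh3, DIAD, THF, 0 °C to rt
Reagents that add atoms: isofraxidin (27), COc1cc2ccc(=O)oc2c(OC)c1O
Why: Mitsunobu etherification: the acidic 7-hydroxycoumarin protonates the betaine and its phenoxide displaces the oxyphosphonium group at primary C11, a reaction that touches no stereocentre and whose neutral conditions spare the ketal, the alkene and the lactone.

Step 16
Reactants: 28 ketal ether
Product: 29 target, 7-{[(1R,4aR,8aS)-2,5,5,8a-tetramethyl-6-oxo-1,4,4a,5,6,7,8,8a-octahydronaphthalen-1-yl]methoxy}-6,8-dimethoxy-2H-chromen-2-one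
Conditions: 1 M aq HCl, THF, rt
Reagents that add atoms: water, O
Why: Acid-catalysed ketal hydrolysis, accelerated by relief of strain next to the gem-dimethyl group, proceeds under conditions too mild to move the trisubstituted alkene, cleave the alkyl aryl ether or open the coumarin lactone, and no stereocentre can epimerise because neither C5 nor C9 is α to the C3 carbonyl.

Compound list
1 | (S)-carvone, (5S)-2-methyl-5-(prop-1-en-2-yl)cyclohex-2-en-1-one | O=C1C(C)=CC[C@H](C(C)=C)C1 | starting material
2 | lithium (5S)-2-methyl-5-(prop-1-en-2-yl)cyclohex-1-en-1-olate | [Li]OC1=C(C)CC[C@H](C(C)=C)C1 | intermediate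
3 | (5S)-dihydrocarvone, C2 epimer mixture | O=C1C(C)CC[C@H](C(C)=C)C1 | intermediate
4 | ethyl vinyl ketone (pent-1-en-3-one) | CCC(=O)C=C | starting material
5 | (2S,5S)-2-methyl-2-(3-oxopentyl)-5-(prop-1-en-2-yl)cyclohexan-1-one | CCC(=O)CC[C@]1(C)CC[C@H](C(C)=C)CC1=O | intermediate
6 | 5-hydroxy ketol (10β-CH3, 7α-isopropenyl; C4 and C5 uncontrolled and erased on dehydration) | O=C1CC[C@]2(C)CC[C@H](C(C)=C)CC2(O)C1C | intermediate
7 | (4aS,7S)-1,4a-dimethyl-7-(prop-1-en-2-yl)-4,4a,5,6,7,8-hexahydronaphthalen-2(3H)-one | O=C1CC[C@]2(C)CC[C@H](C(C)=C)CC2=C1C | intermediate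
8 | lithium C3–C4 enolate of the trans-fused (5α-H) dihydro ketone | [Li]OC1=C(C)[C@@H]2C[C@@H](C(C)=C)CC[C@@]2(C)CC1 | intermediate
9 | (4aS,7S,8aR)-1,1,4a-trimethyl-7-(prop-1-en-2-yl)octahydronaphthalen-2(1H)-one | O=C1CC[C@]2(C)CC[C@H](C(C)=C)C[C@H]2C1(C)C | intermediate
10 | 3,3-ethylenedioxy-7α-isopropenyl-4,4,10β-trimethyl-trans-decalin (5α-H) | C1COC2(O1)CC[C@]3(C)CC[C@H](C(C)=C)C[C@H]3C2(C)C | intermediate
11 | secondary ozonide (3-methyl-1,2,4-trioxolan-3-yl group at C7α; ozonide carbon uncontrolled) | C1COC2(O1)CC[C@]3(C)CC[C@H](C4(C)OCOO4)C[C@H]3C2(C)C | intermediate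
12 | 7α-acetyl-3,3-ethylenedioxy-4,4,10β-trimethyl-trans-decalin (5α-H) | C1COC2(O1)CC[C@]3(C)CC[C@H](C(C)=O)C[C@H]3C2(C)C | intermediate
13 | 7α-acetoxy-3,3-ethylenedioxy-4,4,10β-trimethyl-trans-decalin (5α-H) | C1COC2(O1)CC[C@]3(C)CC[C@H](OC(C)=O)C[C@H]3C2(C)C | intermediate
14 | 3,3-ethylenedioxy-4,4,10β-trimethyl-trans-decalin-7α-ol (5α-H) | C1COC2(O1)CC[C@]3(C)CC[C@H](O)C[C@H]3C2(C)C | intermediate
15 | 3,3-ethylenedioxy-4,4,10β-trimethyl-trans-decalin-7-one (5α-H) | C1COC2(O1)CC[C@]3(C)CCC(=O)C[C@H]3C2(C)C | intermediate
16 | lithium C7–C8 enolate of 15 | C1COC2(O1)CC[C@]3(C)CC=C(O[Li])C[C@H]3C2(C)C | intermediate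
17 | 3,3-ethylenedioxy-11-nordriman-7-one (8α-CH3, 5α-H) | C1COC2(O1)CC[C@]3(C)C[C@H](C)C(=O)C[C@H]3C2(C)C | intermediate
18 | bromomagnesium C7–C8 enolate of 17 | C1COC2(O1)CC[C@]3(C)CC(C)=C(O[Mg]Br)C[C@H]3C2(C)C | intermediate
19 | 3,3-ethylenedioxy-7-(trimethylsilyloxy)-11-nordrim-7-ene | C1COC2(O1)CC[C@]3(C)CC(C)=C(O[Si](C)(C)C)C[C@H]3C2(C)C | intermediate
20 | 3,3-ethylenedioxy-11-nordrim-8-en-7-one | C1COC2(O1)CC[C@]3(C)C=C(C)C(=O)C[C@H]3C2(C)C | intermediate
21 | 3,3-ethylenedioxy-11-nordrim-8-en-7α-ol | C1COC2(O1)CC[C@]3(C)C=C(C)[C@H](O)C[C@H]3C2(C)C | intermediate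
22 | tributyl(iodomethyl)stannane | CCCC[Sn](CCCC)(CCCC)CI | starting material
23 | potassium alkoxide of 21 | C1COC2(O1)CC[C@]3(C)C=C(C)[C@H](O[K])C[C@H]3C2(C)C | intermediate
24 | 3,3-ethylenedioxy-7α-(tributylstannylmethoxy)-11-nordrim-8-ene | C1COC2(O1)CC[C@]3(C)C=C(C)[C@H](OC[Sn](CCCC)(CCCC)CCCC)C[C@H]3C2(C)C | intermediate
25 | 3,3-ethylenedioxy-7α-(lithiomethoxy)-11-nordrim-8-ene | C1COC2(O1)CC[C@]3(C)C=C(C)[C@H](OC[Li])C[C@H]3C2(C)C | intermediate
26 | 3,3-ethylenedioxy-9-epi-drim-7-en-11-ol (5α-H, 9β-H, 10β-CH3) | OC[C@@H]1C(C)=CC[C@H]2C(C)(C)C3(OCCO3)CC[C@]12C | intermediate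
27 | isofraxidin (7-hydroxy-6,8-dimethoxycoumarin) | COc1cc2ccc(=O)oc2c(OC)c1O | starting material
28 | isofraxidin 3,3-ethylenedioxy-9-epi-drim-7-en-11-yl ether | COc1cc2ccc(=O)oc2c(OC)c1OC[C@@H]1C(C)=CC[C@H]2C(C)(C)C3(OCCO3)CC[C@]12C | intermediate
29 | 7-{[(1R,4aR,8aS)-2,5,5,8a-tetramethyl-6-oxo-1,4,4a,5,6,7,8,8a-octahydronaphthalen-1-yl]methoxy}-6,8-dimethoxy-2H-chromen-2-one | COc1cc2ccc(=O)oc2c(OC)c1OC[C@@H]1C(C)=CC[C@H]2C(C)(C)C(=O)CC[C@]12C | target

Total step count: 16. Longest linear sequence: 16 steps (1 to 29). Compounds 4, 22 and 27 are bought and enter directly.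

Steps most likely to fail

Step 2. The remote isopropenyl group may discriminate too weakly between the two faces of the enolate at C10. The base may also polymerise the vinyl ketone or promote a second Michael addition.
- The fallback sets out from 3 and makes the same two bonds, but through a chiral enamine instead of an enolate.
- Ketone 3 is condensed with (R)-1-phenylethylamine (toluene, Dean–Stark) to the N-[(R)-1-phenylethyl] imine F1.
- The more substituted secondary enamine tautomer of F1 adds to 4 under neutral conditions (THF, 40 °C) in an aza-ene-like Michael reaction. The auxiliary shields the face that the substrate already disfavours, so this is the matched pairing, and the product is the C10-alkylated keto imine F2.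
- Aqueous acetic acid hydrolyses F2, and the fallback comes back to the route at dione 5, now isolated. NaOMe in MeOH carries 5 through 6 to 7.

Step 12. Hydride may be delivered to C9 (conjugate reduction) or to the α face of the carbonyl, eroding the 7α configuration on which C9 depends.
- The fallback sets out from 20 and sets C7 by inversion rather than by facial control.
- Luche reduction (NaBH4, CeCl3·7H2O, MeOH, 0 °C) proceeds by axial attack to the pseudoequatorial 7β-alcohol F3.
- Mitsunobu inversion (4-nitrobenzoic acid, PPh3, DIAD, THF) gives the 7α-(4-nitrobenzoate) F4. The SN2′ pathway is closed by the neopentyl C9.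
- Methanolysis (K2CO3, MeOH) comes back to the route at 21.

Step 15. Displacement at the β-branched, axially held C11 by a phenoxide with two ortho substituents may be slow. The activated alcohol could then be consumed by the hydrazide or by elimination.
- The fallback sets out from 26 and separates activation from substitution.
- MsCl and Et3N (CH2Cl2, 0 °C) give the C11 mesylate F5.
- F5 is displaced by the caesium phenoxide of 27 (Cs2CO3, DMF, 60 °C), coming back to the route at 28.

Further compounds
F1 | step 2 | N-[(R)-1-phenylethyl] imine of (5S)-dihydrocarvone | C[C@@H](N=C1C(C)CC[C@H](C(C)=C)C1)c1ccccc1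
F2 | step 2 | N-[(R)-1-phenylethyl] imine of (2S,5S)-2-methyl-2-(3-oxopentyl)-5-(prop-1-en-2-yl)cyclohexan-1-one | C[C@@H](N=C1[C@](C)(CCC(=O)CC)CC[C@H](C(C)=C)C1)c1ccccc1
F3 | step 12 | 3,3-ethylenedioxy-11-nordrim-8-en-7β-ol | C1COC2(O1)CC[C@]3(C)C=C(C)[C@@H](O)C[C@H]3C2(C)C
F4 | step 12 | 3,3-ethylenedioxy-11-nordrim-8-en-7α-yl 4-nitrobenzoate | C1COC2(O1)CC[C@]3(C)C=C(C)[C@H](OC(=O)c4ccc(cc4)[N+](=O)[O-])C[C@H]3C2(C)C
F5 | step 15 | 3,3-ethylenedioxy-9-epi-drim-7-en-11-yl methanesulfonate | CS(=O)(=O)OC[C@@H]1C(C)=CC[C@H]2C(C)(C)C3(OCCO3)CC[C@]12C
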